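Conventions: labdane numbering is used for the carbons of all intermediates. α is the face of the decalin that carries C20 and β is the opposite face (that of H-5). In this sense the target is 2β-acetoxy-3β-hydroxy-19-oxolabd-7-en-15-oic acid with C20, C19 and the C9 chain α, and its descriptors are 2S,3R,4S,5S,9R,10S,13R.

## Analysis of the target

The target is a labdane-type diterpenoid acid with a trans-fused decalin (ring A: C1–C5 and C10; ring B: C5–C10) and a trisubstituted C7=C8 alkene. C9 carries a chain (C11–C15) that ends in the C15 carboxylic acid and holds the remote methyl stereocentre C13 (R). Six of the seven stereocentres are contiguous (C2, C3, C4, C5, C10, C9). C20, the C19 aldehyde and the C9 chain lie on the α face; H-5, H-9, the C18 methyl, the axial C3 hydroxyl and the equatorial C2 acetate lie on the β face. C4 and C10 are both quaternary and stand 1,3 to each other, with C19 and C20 syn-diaxial.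

The sensitive groups are:
- the β-hydroxy aldehyde (O-3/C19), which can undergo retro-aldol cleavage in base;
- the vicinal hydroxy acetate, where the acyl group can migrate from O-2 to O-3;
- the C7=C8 alkene, which can migrate or lactonise under acid and competes with any ring A alkene for oxidants;
- the free acid.

The difficulty lies in the two congested quaternary centres, in C13 (which cannot be relayed from the ring), and in four carbons (C15, C18, C19, C20) that must finish at three different oxidation levels. The strategy rests on one feature: C10 is bonded to C1, and the cis-2,3-diol calls for a C2=C3 alkene. A ring A with that alkene and a carboxyl on C10 is exactly what a [3,3] shift delivers from a δ-lactone that ties a C20 carboxyl on C10 to the oxygen of a vinyl carbinol at C3.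

## Retrosynthetic reasoning

**End game (34 back to 28).** The acetate of 34 is installed last on diol 33, because only then can the equatorial O-2 be told apart from the hindered axial O-3 without protecting groups. Before that the diol is held as an acetonide (32, 31, 30, 29, 28) while C15 is raised to the acid and C19 to the aldehyde. The two primary oxygens are distinguished by a 4-methoxybenzyl ether on O-15 and a benzyl ether on O-19. No C–C bond is cut here.

**C20 (28 back to 24).** The C20 methyl is traced to a carboxylic acid through aldehyde 26 and alcohol 25 (Wolff–Kishner reduction in the forward sense). The reason is that the key step delivers C10 with a carboxyl, and an angular carboxyl is the only handle available on this quaternary carbon.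

**C2–O and C3–O (24 back to 22).** Both C–O bonds are removed together to give the C2=C3 alkene of 22. Forward, a cis-dihydroxylation must come from the β face, which is the open one because C19 and C20 are both axial on the α face. It must also spare C7=C8.

**C1–C10, the key disconnection (22 back to 19).** Cutting C1–C10 and rejoining C3 to the carboxyl oxygen in a retro-[3,3] sense turns ring A into the lactone ring of 19, via silyl ester 21 and ketene acetal 20. This is chosen over any other ring A bond because it removes the quaternary C10 stereocentre and the ring in one step. It leaves a bicyclic lactone whose C3 centre dictates the C10 configuration on the way forward.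

**C5–C6 and C9–C10 (19 back to 13 and 18).** The cyclohexene ring B with its cis-fused lactone is a Diels–Alder adduct of unsaturated lactone 13 and diene 18. The forward reaction has to be regioselective (diene CH2 terminus to C5), endo (C9 chain cis to C20) and selective for the lactone face anti to the C4 methyl.

**Lactone 13 back to 6.** The C5=C10 bond and the ring C–O bond are cut to aldehyde 9 and phosphonate 10 (Z-selective olefination, then lactonisation through 11 and 12). Aldehyde 9 comes from ester 6 by protection and adjustment of oxidation level (7, 8).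

**C4–C19, C4–C18 and C3–C4 (6 back to 1 and 2).** The quaternary C4 is disconnected at its two one-carbon arms, giving 5 and then 4. Two successive chelate-controlled alkylations of a β-hydroxy ester set C4 relative to C3, and their order decides which arm ends α. Hydroxy ester 4 is the resolved form of aldol 3, made from ester 1 and aldehyde 2.

**Diene 18 back to 14.** The diene is the skeleton of 14 with one terminal methyl turned into a vinyl group (15, 16, 17). C13 and the whole side chain are therefore bought from the chiral pool and never have to be made.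

## Alternatives that were turned down

**Alternative 1:** iridium-catalysed allylic dearomatisation. The disconnection is C9–C10, which opens ring B and flattens ring A to the salicylate A2 carrying a dienyl carbonate on C5. Forward, an allyl–iridium unit formed from the carbonate would be attacked at its inner terminus C9 by the para carbon C10 of the phenoxide. This closes ring B and leaves the cross-conjugated dienone A1.
- For it: C9 and quaternary C10 are set by a catalyst from an achiral arene, the C3 oxygen and C19 (as an ester) are already in place, and the bicycle is reached in very few steps. On catalytic asymmetric induction and brevity to the bicycle this route is stronger than the chosen one.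
- Against it: A1 is still far from the target. C4 is trigonal and must be made quaternary by a reductive methylation that also has to set C5 trans, next to C10. O-2 has to be introduced and C3 reduced to the axial alcohol. The C9 vinyl group has to be grown into the full chain, including C13, by a second asymmetric operation. The dienone is also prone to dienone–phenol rearrangement.
- In its place the chosen route offers C4 (with C18 and C19 in their final connectivity), C13 and the whole chain in the molecule before ring A closes, and substrate relay (C3 to C10) instead of a demanding catalyst-controlled quaternary centre.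

**Alternative 2:** intramolecular Diels–Alder reaction. The disconnection cuts C5–C10 and C8–C9 and opens both rings to the acyclic trienoate A4. In A4 an (E)-C9=C10 enoate and a C5=C6–C7(OSi)=C8 diene are joined through C1–C4, with the C2/C3 acetonide and quaternary C4 in the tether. Forward, heating would close rings A and B together to give A3.
- For it: two rings and four stereocentres form in one step. The diol is already in place as an acetonide, so the chemoselective dihydroxylation that the chosen route must manage never arises; on this point the alternative is stronger.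
- Against it: the dienophile reacts at its fully substituted carbon C10 and the diene at a neopentyl terminus (C5 next to C4), so a hot reaction with a labile silyl enol ether is expected. The C8 stereocentre is made only to be erased when C7=C8 is installed. C11 is a single ester carbon, so C12–C16 with C13 must be attached later beside the hindered C9. A4 itself needs a long linear synthesis with its own C2/C3/C4 triad.
- The chosen route splits the same task into two pericyclic steps with fewer constraints each, and carries the finished side chain from the start.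

**Alternative 3:** hydroxyl-directed cyclopropanation. The disconnection is C4–C18, made last on an intact bicycle. The exocyclic enol ether A6 (C4=C19–OMe) would be cyclopropanated under Simmons–Smith conditions, directed by the 3β-hydroxyl, to give the spiro methoxycyclopropane A5. Acid would then open it to the C18 methyl and the C19 aldehyde.
- For it: the most congested centre is solved by reagent delivery from a neighbouring group, and C19 arrives directly at the aldehyde level. This is stronger than the chosen route, which needs a deprotection and an oxidation at C19.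
- Against it: this is a tactic for one centre and not a plan for the skeleton. The decalin with C5, C9, C10, the chain and the 2,3-dioxygenation must come from a separate construction ending in a hindered, epimerisable α-oxygenated C4 ketone. The acidic ring opening threatens the silyl ether, the C7=C8 alkene and the new β-hydroxy aldehyde.
- The chosen route sets C4 at the outset in an acyclic, chelate-controlled alkylation and then uses it as a controlling element for the Diels–Alder facial selectivity, instead of treating it as a late problem.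

Key step: step 15

Assumption (remark on the chemistry): OsO4 is taken to attack the cis-disubstituted C2=C3 alkene faster than the trisubstituted, doubly flanked C7=C8 alkene; a fallback is given in case this does not hold.

## Route

Step 1
Reactants: 1 propan-2-yl acetate; 2 acrolein
Product: 3 rac-propan-2-yl 3-hydroxypent-4-enoate
Conditions: LiN(i-Pr)2 (1.05 equiv), THF, −78 °C; then 2; aq. NH4Cl
Reagents that add atoms: none
Why: Aldol addition of the lithium ester enolate to the aldehyde carbon of 2 (1,2-addition is the kinetic path at −78 °C); the racemate is accepted because step 2 resolves it, and the isopropyl ester is used so that Ti(Oi-Pr)4 in step 2 cannot exchange the ester alkoxide.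

Step 2
Reactants: 3 rac-propan-2-yl 3-hydroxypent-4-enoate
Product: 4 propan-2-yl (3S)-3-hydroxypent-4-enoate
Conditions: Ti(Oi-Pr)4 (0.1 equiv), D-(−)-diisopropyl tartrate (0.15 equiv), t-BuOOH (0.6 equiv), 4 Å MS, CH2Cl2, −20 °C, run past half conversion
Reagents that add atoms: none
Why: Sharpless kinetic resolution of a secondary vinyl carbinol: with the D-tartrate the (R)-alcohol should be epoxidised much faster, so the (S)-alcohol is recovered; this sets C3, from which C4 and later C10 are relayed.

Step 3
Reactants: 4 propan-2-yl (3S)-3-hydroxypent-4-enoate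
Product: 5 propan-2-yl (2R,3R)-3-hydroxy-2-methylpent-4-enoate
Conditions: LiN(i-Pr)2 (2.2 equiv), THF, −78 → −20 °C; MeI, DMPU, −78 → −10 °C; aq. NH4Cl
Reagents that add atoms: iodomethane, CI
Why: Fráter–Seebach alkylation: the chelated dilithium alkoxide–enolate is methylated on the face away from the vinyl group, which should give the 2,3-anti ester (the C3 descriptor changes from S to R only because the CIP priorities change).

Step 4
Reactants: 5 propan-2-yl (2R,3R)-3-hydroxy-2-methylpent-4-enoate
Product: 6 propan-2-yl (2R,3R)-2-[(benzyloxy)methyl]-3-hydroxy-2-methylpent-4-enoate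
Conditions: LiN(i-Pr)2 (2.3 equiv), THF, −78 → −20 °C; BnOCH2Cl, DMPU, −78 → −30 °C; aq. NH4Cl
Reagents that add atoms: benzyl chloromethyl ether, ClCOCc1ccccc1
Why: Second Fráter–Seebach alkylation: the re-formed chelated enolate is attacked on the same face, so the benzyloxymethyl arm (C19) ends anti to the hydroxyl and the methyl (C18) syn, which is the C4 configuration of the target. The reactive α-chloro ether is chosen because the enolate is fully substituted.

Step 5
Reactants: 6 propan-2-yl (2R,3R)-2-[(benzyloxy)methyl]-3-hydroxy-2-methylpent-4-enoate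
Product: 7 propan-2-yl (2R,3R)-2-[(benzyloxy)methyl]-2-methyl-3-[(triethylsilyl)oxy]pent-4-enoate
Conditions: Et3SiOTf, 2,6-lutidine, CH2Cl2, −78 → 0 °C
Reagents that add atoms: triethylsilyl trifluoromethanesulfonate, CC[Si](CC)(CC)OS(=O)(=O)C(F)(F)F
Why: Silylation of the hindered secondary allylic alcohol with a silyl triflate; the triethylsilyl group blocks retro-aldol and silyl-free side reactions in steps 6–8 and is labile enough to fall off in the lactonisation of step 9.

Step 6
Reactants: 7 propan-2-yl (2R,3R)-2-[(benzyloxy)methyl]-2-methyl-3-[(triethylsilyl)oxy]pent-4-enoate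
Product: 8 (2R,3R)-2-[(benzyloxy)methyl]-2-methyl-3-[(triethylsilyl)oxy]pent-4-en-1-ol
Conditions: i-Bu2AlH (2.5 equiv), CH2Cl2, −78 → 0 °C; aq. potassium sodium tartrate
Reagents that add atoms: none
Why: Hydride reduction of the hindered ester to the primary alcohol; full reduction and reoxidation is preferred to a partial reduction that is hard to stop at a neopentyl aldehyde.

Step 7
Reactants: 8 (2R,3R)-2-[(benzyloxy)methyl]-2-methyl-3-[(triethylsilyl)oxy]pent-4-en-1-ol
Product: 9 (2R,3R)-2-[(benzyloxy)methyl]-2-methyl-3-[(triethylsilyl)oxy]pent-4-enal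
Conditions: Dess–Martin periodinane, NaHCO3, CH2Cl2, 0 → 23 °C
Reagents that add atoms: none
Why: Dess–Martin oxidation of a neopentyl primary alcohol; the aldehyde has no α-hydrogen and so cannot epimerise or eliminate.

Step 8
Reactants: 9 (2R,3R)-2-[(benzyloxy)methyl]-2-methyl-3-[(triethylsilyl)oxy]pent-4-enal; 10 methyl bis(2,2,2-trifluoroethyl)phosphonoacetate
Product: 11 methyl (2Z,4R,5R)-4-[(benzyloxy)methyl]-4-methyl-5-[(triethylsilyl)oxy]hepta-2,6-dienoate
Conditions: KN(SiMe3)2, 18-crown-6, THF, −78 → −40 °C
Reagents that add atoms: none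
Why: Still–Gennari olefination: the electron-poor phosphonate eliminates from the kinetic adduct and should give the (Z)-enoate, the geometry that lets O-3 reach the ester carbonyl.

Step 9
Reactants: 11 methyl (2Z,4R,5R)-4-[(benzyloxy)methyl]-4-methyl-5-[(triethylsilyl)oxy]hepta-2,6-dienoate
Product: 13 (5R,6R)-5-[(benzyloxy)methyl]-6-ethenyl-5-methyl-5,6-dihydro-2H-pyran-2-one, via hydroxy enoate 12 (not isolated)
Conditions: camphorsulfonic acid (0.2 equiv), MeOH/CH2Cl2, 0 → 23 °C; then toluene, 80 °C
Reagents that add atoms: none
Why: Acid-catalysed desilylation followed by lactonisation (intramolecular transesterification) of the (Z)-δ-hydroxy enoate closes the unsaturated δ-lactone; no stereocentre is touched.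

Step 10
Reactants: 14 (R)-citronellol
Product: 15 1-({[(3R)-3,7-dimethyloct-6-en-1-yl]oxy}methyl)-4-methoxybenzene
Conditions: NaH, 4-methoxybenzyl chloride, Bu4NI (cat.), THF/DMF, 0 → 23 °C
Reagents that add atoms: 4-methoxybenzyl chloride, COc1ccc(CCl)cc1
Why: Williamson etherification; the 4-methoxybenzyl ether withstands the later base, hydride and Wolff–Kishner conditions and can be removed oxidatively beside a benzyl ether.

Step 11
Reactants: 15 1-({[(3R)-3,7-dimethyloct-6-en-1-yl]oxy}methyl)-4-methoxybenzene
Product: 16 (2E,6R)-8-[(4-methoxybenzyl)oxy]-2,6-dimethyloct-2-en-1-ol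
Conditions: SeO2 (0.3 equiv), t-BuOOH (3 equiv), salicylic acid (0.1 equiv), CH2Cl2, 23 °C
Reagents that add atoms: tert-butyl hydroperoxide, CC(C)(C)OO; selenium dioxide, O=[Se]=O
Why: SeO2-catalysed allylic oxidation (ene reaction, then [2,3]-sigmatropic shift) is selective for the (E)-methyl group of a trisubstituted alkene; any enal 17 formed by overoxidation converges in step 12.

Step 12
Reactants: 16 (2E,6R)-8-[(4-methoxybenzyl)oxy]-2,6-dimethyloct-2-en-1-ol
Product: 17 (2E,6R)-8-[(4-methoxybenzyl)oxy]-2,6-dimethyloct-2-enal
Conditions: MnO2 (excess), CH2Cl2, 23 °C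
Reagents that add atoms: none
Why: Allylic alcohol oxidation with MnO2 gives the (E)-enal without touching the benzylic ether or the alkene geometry.

Step 13
Reactants: 17 (2E,6R)-8-[(4-methoxybenzyl)oxy]-2,6-dimethyloct-2-enal
Product: 18 1-({[(3R,6E)-3,7-dimethylnona-6,8-dien-1-yl]oxy}methyl)-4-methoxybenzene
Conditions: Ph3PCH3Br, KOt-Bu, THF, 0 °C
Reagents that add atoms: methyltriphenylphosphonium bromide, C[P+](c1ccccc1)(c1ccccc1)c1ccccc1.[Br-]
Why: Wittig methylenation of the enal gives the 1,3-diene with the (E)-trisubstituted alkene intact, so the chain sits "outside" in the s-cis diene.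

Step 14
Reactants: 13 (5R,6R)-5-[(benzyloxy)methyl]-6-ethenyl-5-methyl-5,6-dihydro-2H-pyran-2-one; 18 1-({[(3R,6E)-3,7-dimethylnona-6,8-dien-1-yl]oxy}methyl)-4-methoxybenzene
Product: 19 (3R,4R,4aS,8S,8aR)-4-[(benzyloxy)methyl]-3-ethenyl-8-{(3R)-5-[(4-methoxybenzyl)oxy]-3-methylpentyl}-4,7-dimethyl-3,4,4a,5,8,8a-hexahydro-1H-isochromen-1-one
Conditions: 18 (2.5 equiv), EtAlCl2 (1.2 equiv), CH2Cl2, −40 → 0 °C
Reagents that add atoms: none
Why: Lewis-acid-promoted Diels–Alder reaction: the free CH2 terminus of the diene (C6) bonds to the β-carbon C5, as both the 1-alkyl substituent of the diene and the neopentyl character of C5 demand, and the cis alkene of 13 gives the cis ring fusion. Endo addition of the (E)-diene should place the C9 chain cis to C20 and C4, and the diene should add to the lactone face opposite the pseudo-axial C4 methyl and the C3 vinyl group, which sets C5, C9 and C10 relative to C3/C4.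

Step 15
Reactants: 19 (3R,4R,4aS,8S,8aR)-4-[(benzyloxy)methyl]-3-ethenyl-8-{(3R)-5-[(4-methoxybenzyl)oxy]-3-methylpentyl}-4,7-dimethyl-3,4,4a,5,8,8a-hexahydro-1H-isochromen-1-one
Product: 22 19-benzyloxy-15-(4-methoxybenzyloxy)labda-2,7-dien-20-oic acid, via silyl ketene acetal 20 (not isolated), via trimethylsilyl ester 21 (not isolated)
Conditions: LiN(i-Pr)2 (1.5 equiv), Me3SiCl/Et3N (3 equiv, premixed), THF, −78 → 23 °C; solvent changed to toluene, 110 °C, sealed tube; then aq. citric acid, THF, 23 °C
Reagents that add atoms: none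
Why: LiN(i-Pr)2 removes the only α-hydrogen of the lactone (H-10) and Me3SiCl present in the flask traps the enolate on oxygen as ketene acetal 20 (C10=C20). On heating, the six atoms C10=C20–O–C3–C2=C1 undergo a concerted [3,3]-sigmatropic shift in which C1–C10 forms, C3–O breaks and C2=C3 and the C20 carbonyl appear; silyl ester 21 is hydrolysed to 22 on work-up. The closest known reaction is the Ireland–Claisen rearrangement of δ-lactone silyl ketene acetals that carry a vinyl group on the carbinol carbon, which gives cyclohexene carboxylic acids. Ring A closes as the six-membered carbocycle C10–C1–C2–C3–C4–C5 in the only mode the tether allows: ketene acetal and allyl unit sit in the same lactone ring, so the vinyl group must swing across it from an axial position and the pericyclic array is a boat inside a bicyclo[2.2.2]octene-like transition state. The one new stereocentre, C10, is controlled by C3: the vinyl group lies on the lactone face that carries H-5, C1 can reach C10 only from that face, and C20 is therefore left anti to H-5 (trans-decalin) and syn to C19 and the C9 chain. The C10 configuration of 19 is erased in 20, so only C3, C4, C5 and C9 of the precursor matter. The step needs O- and not C-silylation and no elimination, which the fully substituted enolate carbon and the absence of a β-leaving group should secure; the C2=C3 alkene is necessarily cis because it forms inside the ring.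

Step 16
Reactants: 22 19-benzyloxy-15-(4-methoxybenzyloxy)labda-2,7-dien-20-oic acid
Product: 23 19-benzyloxy-2β,3β-dihydroxy-15-(4-methoxybenzyloxy)labd-7-en-20-oic acid
Conditions: OsO4 (0.05 equiv), N-methylmorpholine N-oxide (1.05 equiv), acetone/H2O, 0 → 23 °C
Reagents that add atoms: osmium tetroxide, O=[Os](=O)(=O)=O; N-methylmorpholine N-oxide, C[N+]1([O-])CCOCC1; water, O
Why: Catalytic cis-dihydroxylation with OsO4: the α face of C2=C3 is closed by the axial C20 carboxyl and the axial C19 arm, so both hydroxyls should enter from the β face. The cis-disubstituted C2=C3 alkene with its free C1 methylene is expected to react before the trisubstituted C7=C8 alkene flanked by the C8 methyl and the C9 chain, and the oxidant is limited to one equivalent.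

Step 17
Reactants: 23 19-benzyloxy-2β,3β-dihydroxy-15-(4-methoxybenzyloxy)labd-7-en-20-oic acid
Product: 24 19-benzyloxy-2β,3β-(isopropylidenedioxy)-15-(4-methoxybenzyloxy)labd-7-en-20-oic acid
Conditions: 2,2-dimethoxypropane, pyridinium p-toluenesulfonate (cat.), acetone, 23 °C
Reagents that add atoms: 2,2-dimethoxypropane, COC(C)(C)OC
Why: Acid-catalysed acetal exchange locks the cis-diol as its acetonide, which is stable to hydride, hot KOH/hydrazine, dissolving metal and the oxidations that follow.

Step 18
Reactants: 24 19-benzyloxy-2β,3β-(isopropylidenedioxy)-15-(4-methoxybenzyloxy)labd-7-en-20-oic acid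
Product: 25 19-benzyloxy-2β,3β-(isopropylidenedioxy)-15-(4-methoxybenzyloxy)labd-7-en-20-ol
Conditions: LiAlH4, THF, 0 → 66 °C; H2O, aq. NaOH
Reagents that add atoms: none
Why: LiAlH4 reduction of the hindered tertiary carboxylic acid to the neopentyl C20 alcohol; ethers, acetonide and the isolated alkene are inert.

Step 19
Reactants: 25 19-benzyloxy-2β,3β-(isopropylidenedioxy)-15-(4-methoxybenzyloxy)labd-7-en-20-ol
Product: 26 19-benzyloxy-2β,3β-(isopropylidenedioxy)-15-(4-methoxybenzyloxy)labd-7-en-20-al
Conditions: Dess–Martin periodinane, NaHCO3, CH2Cl2, 23 °C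
Reagents that add atoms: none
Why: Dess–Martin oxidation to the angular aldehyde, which cannot enolise.

Step 20
Reactants: 26 19-benzyloxy-2β,3β-(isopropylidenedioxy)-15-(4-methoxybenzyloxy)labd-7-en-20-al
Product: 28 19-benzyloxy-2β,3β-(isopropylidenedioxy)-15-(4-methoxybenzyloxy)labd-7-ene, via hydrazone 27 (not isolated)
Conditions: N2H4·H2O, KOH, diethylene glycol, 130 °C then 200 °C
Reagents that add atoms: none
Why: Wolff–Kishner reduction in the Huang-Minlon form: hydrazone 27 loses N2 in hot base and leaves the C20 methyl group; benzyl-type ethers, the acetonide and the unconjugated alkene tolerate KOH at 200 °C.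

Step 21
Reactants: 28 19-benzyloxy-2β,3β-(isopropylidenedioxy)-15-(4-methoxybenzyloxy)labd-7-ene
Product: 29 19-benzyloxy-2β,3β-(isopropylidenedioxy)labd-7-en-15-ol
Conditions: DDQ, CH2Cl2/pH 7 buffer, 0 → 23 °C
Reagents that add atoms: none
Why: Oxidative cleavage of the electron-rich 4-methoxybenzyl ether by DDQ (hydride abstraction, then hydrolysis) frees O-15; the plain benzyl ether on O-19 reacts much more slowly.

Step 22
Reactants: 29 19-benzyloxy-2β,3β-(isopropylidenedioxy)labd-7-en-15-ol
Product: 30 19-benzyloxy-2β,3β-(isopropylidenedioxy)labd-7-en-15-oic acid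
Conditions: TEMPO (0.2 equiv), PhI(OAc)2 (2.2 equiv), MeCN/H2O, 23 °C
Reagents that add atoms: water, O
Why: Nitroxyl-catalysed oxidation of the primary alcohol through the aldehyde hydrate to the carboxylic acid; the hindered alkene, the acetonide and the benzyl ether should not be affected.

Step 23
Reactants: 30 19-benzyloxy-2β,3β-(isopropylidenedioxy)labd-7-en-15-oic acid
Product: 31 19-hydroxy-2β,3β-(isopropylidenedioxy)labd-7-en-15-oic acid
Conditions: Li, NH3(l)/THF, −78 °C; solid NH4Cl
Reagents that add atoms: none
Why: Dissolving-metal cleavage of the benzyl ether (C–O scission of the arene radical anion); the lithium carboxylate, the acetonide and the isolated trisubstituted alkene are not reduced.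

Step 24
Reactants: 31 19-hydroxy-2β,3β-(isopropylidenedioxy)labd-7-en-15-oic acid
Product: 32 2β,3β-(isopropylidenedioxy)-19-oxolabd-7-en-15-oic acid
Conditions: Dess–Martin periodinane, pyridine, CH2Cl2, 0 → 23 °C
Reagents that add atoms: none
Why: Dess–Martin oxidation of the neopentyl C19 alcohol stops at the aldehyde and leaves the free acid alone; C4 is quaternary, so the aldehyde is configurationally safe.

Step 25
Reactants: 32 2β,3β-(isopropylidenedioxy)-19-oxolabd-7-en-15-oic acid
Product: 33 2β,3β-dihydroxy-19-oxolabd-7-en-15-oic acid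
Conditions: AcOH/H2O (4:1), 45 °C
Reagents that add atoms: none
Why: Aqueous acid hydrolysis of the acetonide; mild acetic acid is chosen to avoid migration of the C7=C8 alkene, and the β-hydroxy aldehyde is safe because retro-aldol cleavage needs base.

Step 26
Reactants: 33 2β,3β-dihydroxy-19-oxolabd-7-en-15-oic acid
Product: 34 2β-acetoxy-3β-hydroxy-19-oxolabd-7-en-15-oic acid (target)
Conditions: Ac2O (1.5 equiv), pyridine, CH2Cl2, −20 → 0 °C; aq. NaHCO3 work-up, then acidification
Reagents that add atoms: acetic anhydride, CC(=O)OC(C)=O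
Why: Selective acylation: the equatorial C2 hydroxyl is far more accessible than the axial C3 hydroxyl, which is flanked by quaternary C4 and is 1,3-diaxial to H-1β and H-5; any mixed anhydride at C15 is hydrolysed on work-up.

## Compound list

1 | propan-2-yl acetate | CC(C)OC(C)=O | starting material
2 | acrolein | C=CC=O | starting material
3 | rac-propan-2-yl 3-hydroxypent-4-enoate | CC(C)OC(=O)CC(O)C=C | intermediate
4 | propan-2-yl (3S)-3-hydroxypent-4-enoate | CC(C)OC(=O)C[C@H](O)C=C | intermediate
5 | propan-2-yl (2R,3R)-3-hydroxy-2-methylpent-4-enoate | CC(C)OC(=O)[C@H](C)[C@H](O)C=C | intermediate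
6 | propan-2-yl (2R,3R)-2-[(benzyloxy)methyl]-3-hydroxy-2-methylpent-4-enoate | CC(C)OC(=O)[C@](C)(COCc1ccccc1)[C@H](O)C=C | intermediate
7 | propan-2-yl (2R,3R)-2-[(benzyloxy)methyl]-2-methyl-3-[(triethylsilyl)oxy]pent-4-enoate | CC(C)OC(=O)[C@](C)(COCc1ccccc1)[C@H](O[Si](CC)(CC)CC)C=C | intermediate
8 | (2R,3R)-2-[(benzyloxy)methyl]-2-methyl-3-[(triethylsilyl)oxy]pent-4-en-1-ol | OC[C@](C)(COCc1ccccc1)[C@H](O[Si](CC)(CC)CC)C=C | intermediate
9 | (2R,3R)-2-[(benzyloxy)methyl]-2-methyl-3-[(triethylsilyl)oxy]pent-4-enal | O=C[C@](C)(COCc1ccccc1)[C@H](O[Si](CC)(CC)CC)C=C | intermediate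
10 | methyl bis(2,2,2-trifluoroethyl)phosphonoacetate | COC(=O)CP(=O)(OCC(F)(F)F)OCC(F)(F)F | starting material
11 | methyl (2Z,4R,5R)-4-[(benzyloxy)methyl]-4-methyl-5-[(triethylsilyl)oxy]hepta-2,6-dienoate | COC(=O)/C=C\[C@](C)(COCc1ccccc1)[C@H](O[Si](CC)(CC)CC)C=C | intermediate
12 | methyl (2Z,4R,5R)-4-[(benzyloxy)methyl]-5-hydroxy-4-methylhepta-2,6-dienoate (hydroxy enoate, not isolated) | COC(=O)/C=C\[C@](C)(COCc1ccccc1)[C@H](O)C=C | intermediate
13 | (5R,6R)-5-[(benzyloxy)methyl]-6-ethenyl-5-methyl-5,6-dihydro-2H-pyran-2-one | O=C1C=C[C@](C)(COCc2ccccc2)[C@@H](C=C)O1 | intermediate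
14 | (R)-citronellol | CC(C)=CCC[C@@H](C)CCO | starting material
15 | 1-({[(3R)-3,7-dimethyloct-6-en-1-yl]oxy}methyl)-4-methoxybenzene | CC(C)=CCC[C@@H](C)CCOCc1ccc(OC)cc1 | intermediate
16 | (2E,6R)-8-[(4-methoxybenzyl)oxy]-2,6-dimethyloct-2-en-1-ol | OC/C(C)=C/CC[C@@H](C)CCOCc1ccc(OC)cc1 | intermediate
17 | (2E,6R)-8-[(4-methoxybenzyl)oxy]-2,6-dimethyloct-2-enal | O=C/C(C)=C/CC[C@@H](C)CCOCc1ccc(OC)cc1 | intermediate
18 | 1-({[(3R,6E)-3,7-dimethylnona-6,8-dien-1-yl]oxy}methyl)-4-methoxybenzene | C=C/C(C)=C/CC[C@@H](C)CCOCc1ccc(OC)cc1 | intermediate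
19 | (3R,4R,4aS,8S,8aR)-4-[(benzyloxy)methyl]-3-ethenyl-8-{(3R)-5-[(4-methoxybenzyl)oxy]-3-methylpentyl}-4,7-dimethyl-3,4,4a,5,8,8a-hexahydro-1H-isochromen-1-one (cis-fused lactone joining C20 to O–C3; key-step precursor) | O=C1O[C@H](C=C)[C@@](C)(COCc2ccccc2)[C@H]3CC=C(C)[C@@H](CC[C@@H](C)CCOCc4ccc(OC)cc4)[C@@H]13 | intermediate
20 | trimethylsilyl ketene acetal of 19 (C10=C20, O-silylated; not isolated) | C[Si](C)(C)OC1=C2[C@H](CC[C@@H](C)CCOCc3ccc(OC)cc3)C(C)=CC[C@@H]2[C@](C)(COCc4ccccc4)[C@@H](C=C)O1 | intermediate
21 | trimethylsilyl 19-benzyloxy-15-(4-methoxybenzyloxy)labda-2,7-dien-20-oate (not isolated) | C1C=C[C@@](C)(COCc2ccccc2)[C@H]3CC=C(C)[C@@H](CC[C@@H](C)CCOCc4ccc(OC)cc4)[C@]13C(=O)O[Si](C)(C)C | intermediate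
22 | 19-benzyloxy-15-(4-methoxybenzyloxy)labda-2,7-dien-20-oic acid (trans-decalin; C20, C19 and C11 α; 13R) | C1C=C[C@@](C)(COCc2ccccc2)[C@H]3CC=C(C)[C@@H](CC[C@@H](C)CCOCc4ccc(OC)cc4)[C@]13C(=O)O | intermediate
23 | 19-benzyloxy-2β,3β-dihydroxy-15-(4-methoxybenzyloxy)labd-7-en-20-oic acid | O[C@H]1C[C@@]2(C(=O)O)[C@H](CC[C@@H](C)CCOCc3ccc(OC)cc3)C(C)=CC[C@@H]2[C@](C)(COCc4ccccc4)[C@H]1O | intermediate
24 | 19-benzyloxy-2β,3β-(isopropylidenedioxy)-15-(4-methoxybenzyloxy)labd-7-en-20-oic acid | CC1(C)O[C@H]2C[C@@]3(C(=O)O)[C@H](CC[C@@H](C)CCOCc4ccc(OC)cc4)C(C)=CC[C@@H]3[C@](C)(COCc5ccccc5)[C@H]2O1 | intermediate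
25 | 19-benzyloxy-2β,3β-(isopropylidenedioxy)-15-(4-methoxybenzyloxy)labd-7-en-20-ol | CC1(C)O[C@H]2C[C@@]3(CO)[C@H](CC[C@@H](C)CCOCc4ccc(OC)cc4)C(C)=CC[C@@H]3[C@](C)(COCc5ccccc5)[C@H]2O1 | intermediate
26 | 19-benzyloxy-2β,3β-(isopropylidenedioxy)-15-(4-methoxybenzyloxy)labd-7-en-20-al | CC1(C)O[C@H]2C[C@@]3(C=O)[C@H](CC[C@@H](C)CCOCc4ccc(OC)cc4)C(C)=CC[C@@H]3[C@](C)(COCc5ccccc5)[C@H]2O1 | intermediate
27 | hydrazone of 26 at C20 (not isolated) | CC1(C)O[C@H]2C[C@@]3(C=NN)[C@H](CC[C@@H](C)CCOCc4ccc(OC)cc4)C(C)=CC[C@@H]3[C@](C)(COCc5ccccc5)[C@H]2O1 | intermediate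
28 | 19-benzyloxy-2β,3β-(isopropylidenedioxy)-15-(4-methoxybenzyloxy)labd-7-ene | CC1(C)O[C@H]2C[C@@]3(C)[C@H](CC[C@@H](C)CCOCc4ccc(OC)cc4)C(C)=CC[C@@H]3[C@](C)(COCc5ccccc5)[C@H]2O1 | intermediate
29 | 19-benzyloxy-2β,3β-(isopropylidenedioxy)labd-7-en-15-ol | CC1(C)O[C@H]2C[C@@]3(C)[C@H](CC[C@@H](C)CCO)C(C)=CC[C@@H]3[C@](C)(COCc4ccccc4)[C@H]2O1 | intermediate
30 | 19-benzyloxy-2β,3β-(isopropylidenedioxy)labd-7-en-15-oic acid | CC1(C)O[C@H]2C[C@@]3(C)[C@H](CC[C@@H](C)CC(=O)O)C(C)=CC[C@@H]3[C@](C)(COCc4ccccc4)[C@H]2O1 | intermediate
31 | 19-hydroxy-2β,3β-(isopropylidenedioxy)labd-7-en-15-oic acid | CC1(C)O[C@H]2C[C@@]3(C)[C@H](CC[C@@H](C)CC(=O)O)C(C)=CC[C@@H]3[C@](C)(CO)[C@H]2O1 | intermediate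
32 | 2β,3β-(isopropylidenedioxy)-19-oxolabd-7-en-15-oic acid | CC1(C)O[C@H]2C[C@@]3(C)[C@H](CC[C@@H](C)CC(=O)O)C(C)=CC[C@@H]3[C@](C)(C=O)[C@H]2O1 | intermediate
33 | 2β,3β-dihydroxy-19-oxolabd-7-en-15-oic acid | O[C@H]1C[C@@]2(C)[C@H](CC[C@@H](C)CC(=O)O)C(C)=CC[C@@H]2[C@](C)(C=O)[C@H]1O | intermediate
34 | (3R)-5-[(1R,4aS,5S,6R,7S,8aS)-7-acetoxy-5-formyl-6-hydroxy-2,5,8a-trimethyl-1,4,4a,5,6,7,8,8a-octahydronaphthalen-1-yl]-3-methylpentanoic acid (2β-acetoxy-3β-hydroxy-19-oxolabd-7-en-15-oic acid) | CC(=O)O[C@H]1C[C@@]2(C)[C@H](CC[C@@H](C)CC(=O)O)C(C)=CC[C@@H]2[C@](C)(C=O)[C@H]1O | target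

## Step count and risks

Total: 26 steps. Longest linear sequence: 22 steps (steps 1–9, then 14–26). The diene branch (steps 10–13) joins at step 14.

**Step 15 (key step).** The most likely failure is slow or incomplete deprotonation at the hindered ring-fusion carbon, or thermal breakdown of the ketene acetal before the lactone, cis-fused to ring B, can reach the strained boat transition state.

Fallback, from 19 back to 22: the C1–C10 bond is made by enolate alkylation instead of a sigmatropic shift.
- 9-BBN in THF, then NaBO3·4H2O, should hydroborate only the monosubstituted vinyl group and give the primary alcohol F1.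
- I2, PPh3 and imidazole give the iodide F2.
- KN(SiMe3)2 in THF (−78 → 0 °C) closes ring A by intramolecular C-alkylation of the lactone enolate. The tether reaches C10 from the face of H-5, so the same C10 configuration results, giving the bridged lactone F3.
- KOH in MeOH/H2O opens the lactone, and allyl bromide in DMF traps the carboxylate as the hydroxy allyl ester F4.
- Dess–Martin oxidation gives the 3-ketone F5.
- KN(SiMe3)2 and PhNTf2 give the C2=C3 enol triflate F6; C4 is quaternary, so only C2 can enolise.
- Pd(PPh3)4 with HCO2H/Et3N reduces the enol triflate to the alkene and removes the allyl ester in the same operation, giving 22.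

**Step 14.** The most likely failure is a slow cycloaddition to a lactone whose β-carbon is neopentyl. Polymerisation of the diene by the Lewis acid and erosion of the endo and facial preferences would then take over.

Fallback, from 9 (with 18) back to 19: the dienophile is activated by a second ester on C10.
- Knoevenagel condensation of 9 with dimethyl malonate (TiCl4, pyridine, THF) gives the alkylidene malonate F7.
- Camphorsulfonic acid in MeOH, then warm toluene, removes the silyl group and lactonises onto the cis ester to give the 3-carbomethoxy lactone F8.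
- F8 is a doubly activated dienophile and should add 18 under mild conditions (ZnCl2, CH2Cl2, 23 °C) with the same regiochemistry and facial sense and with the ring carbonyl endo, giving F9.
- Krapcho demethoxycarbonylation (LiCl, wet DMSO, 140 °C) removes the extra ester and gives 19. Protonation at C10 may also give the C10 epimer of 19, which is of no consequence because C10 becomes trigonal in 20.

**Step 16.** The most likely failure is competing osmylation of the C7=C8 alkene, or over-oxidation to a tetraol.

Fallback, from 22 back to 24: C7=C8 is masked first.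
- I2 and NaHCO3 in MeCN/H2O should lactonise the C20 carboxylate onto the more nucleophilic trisubstituted alkene at its tertiary carbon C8 (trans-diaxial opening of the β-iodonium ion), giving the iodolactone F10.
- OsO4 with N-methylmorpholine N-oxide can then attack only C2=C3, giving diol F11.
- 2,2-Dimethoxypropane with pyridinium p-toluenesulfonate gives the acetonide F12.
- Zn dust in AcOH/THF regenerates the C7=C8 alkene and the C20 acid by reductive elimination, giving 24.

**Step 4.** The most likely failure is O-alkylation of the alkoxide, incomplete reaction of the fully substituted enolate, or loss of facial control in forming the quaternary carbon.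

Fallback, from 5 back to 6: the quaternary carbon is made by an aldol reaction instead of an alkylation.
- The dianion of 5 (LiN(i-Pr)2, 2.2 equiv, THF, −78 °C) is treated with monomeric formaldehyde, which should add with the same facial sense and give diol F13.
- The primary hydroxyl is then benzylated selectively through the stannylene acetal (Bu2SnO, toluene, reflux; then benzyl bromide, Bu4NI), giving 6.

## Further compounds

F1 | step 15 | 3-(2-hydroxyethyl) analogue of 19 (vinyl group hydroborated at C1) | O=C1O[C@H](CCO)[C@@](C)(COCc2ccccc2)[C@H]3CC=C(C)[C@@H](CC[C@@H](C)CCOCc4ccc(OC)cc4)[C@@H]13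
F2 | step 15 | 3-(2-iodoethyl) analogue of 19 | O=C1O[C@H](CCI)[C@@](C)(COCc2ccccc2)[C@H]3CC=C(C)[C@@H](CC[C@@H](C)CCOCc4ccc(OC)cc4)[C@@H]13
F3 | step 15 | 19-benzyloxy-15-(4-methoxybenzyloxy)labd-7-en-20-oic acid 20,3α-lactone (bridged lactone) | O=C1O[C@@H]2CC[C@]13[C@H](CC[C@@H](C)CCOCc4ccc(OC)cc4)C(C)=CC[C@@H]3[C@]2(C)COCc5ccccc5
F4 | step 15 | allyl 19-benzyloxy-3α-hydroxy-15-(4-methoxybenzyloxy)labd-7-en-20-oate | O[C@@H]1CC[C@@]2(C(=O)OCC=C)[C@H](CC[C@@H](C)CCOCc3ccc(OC)cc3)C(C)=CC[C@@H]2[C@]1(C)COCc4ccccc4
F5 | step 15 | allyl 19-benzyloxy-15-(4-methoxybenzyloxy)-3-oxolabd-7-en-20-oate | O=C1CC[C@@]2(C(=O)OCC=C)[C@H](CC[C@@H](C)CCOCc3ccc(OC)cc3)C(C)=CC[C@@H]2[C@]1(C)COCc4ccccc4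
F6 | step 15 | allyl 19-benzyloxy-15-(4-methoxybenzyloxy)-3-(trifluoromethylsulfonyloxy)labda-2,7-dien-20-oate | FC(F)(F)S(=O)(=O)OC1=CC[C@@]2(C(=O)OCC=C)[C@H](CC[C@@H](C)CCOCc3ccc(OC)cc3)C(C)=CC[C@@H]2[C@]1(C)COCc4ccccc4
F7 | step 14 | dimethyl 2-{(2R,3R)-2-[(benzyloxy)methyl]-2-methyl-3-[(triethylsilyl)oxy]pent-4-en-1-ylidene}propanedioate | COC(=O)C(C(=O)OC)=C[C@](C)(COCc1ccccc1)[C@H](O[Si](CC)(CC)CC)C=C
F8 | step 14 | methyl (5R,6R)-5-[(benzyloxy)methyl]-6-ethenyl-5-methyl-2-oxo-5,6-dihydro-2H-pyran-3-carboxylate | COC(=O)C1=C[C@](C)(COCc2ccccc2)[C@@H](C=C)OC1=O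
F9 | step 14 | 8a-methoxycarbonyl derivative of 19 (ester on C10) | O=C1O[C@H](C=C)[C@@](C)(COCc2ccccc2)[C@H]3CC=C(C)[C@@H](CC[C@@H](C)CCOCc4ccc(OC)cc4)[C@@]13C(=O)OC
F10 | step 16 | 19-benzyloxy-7β-iodo-15-(4-methoxybenzyloxy)labd-2-en-20-oic acid 20,8α-lactone | O=C1O[C@]2(C)[C@@H](I)C[C@@H]3[C@](C)(COCc4ccccc4)C=CC[C@]13[C@@H]2CC[C@@H](C)CCOCc5ccc(OC)cc5
F11 | step 16 | 2β,3β-diol of F10 | O=C1O[C@]2(C)[C@@H](I)C[C@@H]3[C@](C)(COCc4ccccc4)[C@@H](O)[C@@H](O)C[C@]13[C@@H]2CC[C@@H](C)CCOCc5ccc(OC)cc5
F12 | step 16 | 2β,3β-acetonide of F11 | O=C1O[C@]2(C)[C@@H](I)C[C@@H]3[C@](C)(COCc4ccccc4)[C@H]6OC(C)(C)O[C@H]6C[C@]13[C@@H]2CC[C@@H](C)CCOCc5ccc(OC)cc5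
F13 | step 4 | propan-2-yl (2R,3R)-3-hydroxy-2-(hydroxymethyl)-2-methylpent-4-enoate | CC(C)OC(=O)[C@](C)(CO)[C@H](O)C=C
A1 | alternative 1 | methyl 5-ethenyl-4a,6-dimethyl-2-oxo-2,4a,5,8-tetrahydronaphthalene-1-carboxylate (ring A dienone with C9 vinyl and C7=C8) | O=C1C=C[C@@]2(C)[C@H](C=C)C(C)=CCC2=C1C(=O)OC
A2 | alternative 1 | methyl 6-hydroxy-2-[(2Z,4E)-6-(methoxycarbonyloxy)-3-methylhexa-2,4-dien-1-yl]-3-methylbenzoate | COC(=O)c1c(O)ccc(C)c1C/C=C(C)\C=C\COC(=O)OC
A3 | alternative 2 | trans-fused C7 tert-butyldimethylsilyl enol ether with C11 methyl ester, 2,3-acetonide and 19-silyl ether | CC1(C)O[C@H]2C[C@@]3(C)[C@H](C(=O)OC)[C@H](C)C(O[Si](C)(C)C(C)(C)C)=C[C@@H]3[C@](C)(CO[Si](C)(C)C(C)(C)C)[C@H]2O1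
A4 | alternative 2 | acyclic trienoate with (E)-C9=C10 enoate, C5=C6–C7(OSi)=C8 diene, 2,3-acetonide and quaternary C4 | C/C=C(O[Si](C)(C)C(C)(C)C)/C=C/[C@](C)(CO[Si](C)(C)C(C)(C)C)[C@H]1OC(C)(C)O[C@H]1C/C(C)=C/C(=O)OC
A5 | alternative 3 | C4 spiro methoxycyclopropane of methyl 2β-(tert-butyldimethylsilyloxy)-3β-hydroxylabd-7-en-15-oate (C18–C19 bond) | CC(C)(C)[Si](C)(C)O[C@H]1C[C@@]2(C)[C@H](CC[C@@H](C)CC(=O)OC)C(C)=CC[C@@H]2[C@@]3(C[C@H]3OC)[C@H]1O
A6 | alternative 3 | C4 exocyclic methyl enol ether (C4=C19–OMe, E/Z mixture) of the same bicycle | CC(C)(C)[Si](C)(C)O[C@H]1C[C@@]2(C)[C@H](CC[C@@H](C)CC(=O)OC)C(C)=CC[C@@H]2C(=COC)[C@H]1O
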